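The earlier runs and the new flask are simulated on assumed constants.

Which of these flasks ends with the most left-handed product, and does moving the temperature, or changing it halfway, buy anything?

| setting | birch | ash | larch | Tuesday's | Sunday's | Saturday's | Wednesday's |
|---|---|---|---|---|---|---|---|
| left-handed substrate | 23 mM | 23 mM | 34 mM | 23 mM | 23 mM | 23 mM | 23 mM |
| right-handed substrate | 23 mM | 23 mM | 34 mM | 23 mM | 23 mM | 23 mM | 23 mM |
| reagent | 13.8 mM | 13.8 mM | 13.8 mM | 13.8 mM | 13.8 mM | 13.8 mM | 13.8 mM |
| catalyst | 1.1 mM | 1.7 mM | 0.76 mM | 0.76 mM | 0.76 mM | 0.76 mM | 0.76 mM |
| temperature | 45 °C | 75 °C | 45 °C | 50 °C | 75 °C |  | 100 °C |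
| remark | run made earlier | run made earlier | run made earlier |  |  | at 50 °C until 30 min, from then on at 100 °C |  |
| time |  |  |  | 1.0 h | 1.0 h | 1.0 h | 1.0 h |

- catalyst is single-handed; left-handed substrate and right-handed substrate are mirror images of each other, charged as a racemate, each of them at the stated concentration
- the analysis behind the earlier runs scatters by 0.3 percentage points, standard deviation

- which flask leads in amount of left-handed product, in percent of the left-handed substrate and right-handed substrate together charged ("all alike" within 1.5 percentage points) (Tuesday's / Sunday's / Saturday's / Wednesday's / all alike)
- how much left-handed product is there at the end, in percent of the left-handed substrate and right-handed substrate together charged: Tuesday's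
- how much left-handed product is there at the end, in percent of the left-handed substrate and right-handed substrate together charged: Sunday's
- how much left-handed product is there at the end, in percent of the left-handed substrate and right-handed substrate together charged: Saturday's
- how much left-handed product is there at the end, in percent of the left-handed substrate and right-handed substrate together charged: Wednesday's

- birch (time / min: left-handed product / %): 6.00: 3.7; 12.0: 7.0; 20.0: 9.3; 25.0: 11.3; 30.0: 12.3; 40.0: 14.5
- ash (time / min: left-handed product / %): 0.667: 1.9; 2.50: 6.6; 4.00: 8.4; 6.00: 10.3; 8.00: 11.7; 12.0: 12.9
- larch (time / min: left-handed product / %): 3.00: 1.5; 5.00: 2.9; 10.0: 4.1; 20.0: 6.6; 40.0: 9.7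

(scatter of a reading: 0.3 percentage points)

The reagent charged is 30.0% of both substrates together, so it is the limiting reagent, and I solve the problem at its two ends. At one end the reagent goes to the left-handed substrate with none to the right-handed, and left-handed product stops at that share. At the other end the reagent is shared evenly between the hands, and left-handed product stops at the even-split ceiling, 15.0%, which is half of the reagent share.

I join the ends by reading the ash table downward. At 75 °C the ash readings gain 4.7 percentage points between 0.667 min and 2.50 min, but 1.2 points between 8.00 min and 12.0 min, and the last of them stands at 12.9%, lower than the ceiling and lower still than the other end. Taking rate as proportional to catalyst, Sunday's has 2.24 times the catalyst multiplied by time of that last reading, so I put Sunday's and the hotter Wednesday's at the ceiling.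

The birch table gives the cold side: Tuesday's has 1.04 times the catalyst multiplied by time of the last birch reading, 14.5%, so Tuesday's lands near the ceiling by another route. Saturday's reaches its change of temperature with 1.04 times the catalyst multiplied by time of the birch reading of 9.3%, so I take that reading as a rough head start for Saturday's. The readings do not tell me whether a hot stretch keeps such a head start, but I commit to Saturday's ending near the ceiling as well. So I expect Tuesday's, Sunday's, Saturday's and Wednesday's within 1.5 points of one another, with no leader.

The forecast differs and gives the lead to Saturday's, with 16%, 15%, 18.5% and 15% for Tuesday's, Sunday's, Saturday's and Wednesday's, reckoning for Saturday's that "half the remaining reagent adds about 7.5%".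

The flasks give all alike: Tuesday's 14.8%, Sunday's 14.4%, Saturday's 14.8%, Wednesday's 15.0%.

    reagent + catalyst + left-handed substrate → catalyst + left-handed product (k = 19.0 M⁻² s⁻¹, Ea = 35.0 kJ mol⁻¹)
    reagent + catalyst + right-handed substrate → catalyst + right-handed product (k = 4.30 M⁻² s⁻¹, Ea = 53.0 kJ mol⁻¹)
    left-handed product ⇌ right-handed product (k = 8.10 × 10⁻⁵ s⁻¹, Ea = 110 kJ mol⁻¹)
    (constants at 50 °C)

Saturday's ends close to the ceiling of 15.0%, with 14.8% left-handed product beside 14.8% right-handed product and 1.20% of its reagent still there. In Sunday's the two products relax into each other with a half-life of 0.0628 h, short against 1.0 h. The same reckoning on the neighbour of Sunday's charged with 5.5 mM of reagent puts its ceiling at 5.98%. That neighbour keeps 2.44% of its reagent and ends with 5.86% left-handed product.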